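**Retrosynthetic overview**
1. Target 7 ⇒ chalcone 6: disconnect the C2–O1 bond of the pyranone ring (enantioselective 6-endo oxa-Michael closure, which sets C2).
2. Chalcone 6 ⇒ acetophenone 3 + veratraldehyde 4: Cα–Cβ enone bond by Claisen–Schmidt condensation.
3. Acetophenone 3 ⇒ 1,2,3,5-tetramethoxybenzene 1 + acetyl chloride: Friedel–Crafts acylation with in-flask ortho-O-demethylation.
4. Ring order: both benzene rings are bought intact; the only ring built is the heterocycle, closed in the last step.

Assumption: the stereocentre in the SMILES reads as 2S (the natural flavanone series), and 1,2,3,5-tetramethoxybenzene is taken as a catalogue starting material.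

**Step 1**
Reactants: 1 tetramethoxybenzene (1,2,3,5-isomer)
Product: 3 phenolic ketone 1-(2-hydroxy-3,4,6-trimethoxyphenyl)ethan-1-one, via tetramethoxyacetophenone 2 (not isolated)
Conditions: AcCl (1.2 equiv), AlCl3 (2.5 equiv), Et2O, 0 °C → rt, 24 h; then ice/2 M HCl
Reagents that add atoms: acetyl chloride, CC(Cl)=O
Why: Friedel–Crafts acylation can only occur at the two equivalent free positions of 1, and AlCl3 chelated to the new carbonyl then cleaves one ortho methyl ether, preferentially the out-of-plane, more Lewis-basic one buttressed by the neighbouring OMe (chelation-assisted aryl methyl ether cleavage), giving the 2-hydroxy-3,4,6 pattern needed for the 5,7,8-trioxygenated A ring; no stereocentre is formed.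

**Step 2**
Reactants: 3 phenolic ketone 1-(2-hydroxy-3,4,6-trimethoxyphenyl)ethan-1-one, 4 veratraldehyde (3,4-dimethoxybenzaldehyde)
Product: 6 (E)-3-(3,4-dimethoxyphenyl)-1-(2-hydroxy-3,4,6-trimethoxyphenyl)prop-2-en-1-one, via aldol adduct 5 (not isolated)
Conditions: KOH (50% aq, 5 equiv), EtOH, rt, 36 h; then 1 M HCl, 0 °C, to pH 4; filter, chromatograph
Reagents that add atoms: none
Why: Claisen–Schmidt (crossed aldol) condensation, in which the phenoxide-enolate of 3 adds to the non-enolisable aldehyde 4 and E1cB loss of water gives the thermodynamic E-enone; in strong base the chalcone is held as its phenoxide and does not close to racemic flavanone, and cold acidification returns the free phenol.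

**Step 3**
Reactants: 6 (E)-3-(3,4-dimethoxyphenyl)-1-(2-hydroxy-3,4,6-trimethoxyphenyl)prop-2-en-1-one
Product: 7 (2S)-2-(3,4-dimethoxyphenyl)-5,7,8-trimethoxy-2,3-dihydro-4H-chromen-4-one
Conditions: tert-leucine-derived thiourea–iminophosphorane (BIMP) cat. (10 mol%, its enantiomer chosen for the 2S product), PhMe (0.05 M), 0 °C, 24–48 h; SiO2 plug at 0 °C; recryst. EtOAc/hexane
Reagents that add atoms: none
Why: Proposed new method: enantioselective 6-endo-trig intramolecular oxa-Michael addition of an unactivated 2'-hydroxychalcone under bifunctional iminophosphorane (superbase/thiourea) catalysis, with N-[3,5-bis(trifluoromethyl)phenyl]-N'-[3,3-dimethyl-1-{[tris(4-methoxyphenyl)-λ5-phosphanylidene]amino}butan-2-yl]thiourea as catalyst (hand to be settled on the first run; both are equally accessible). The iminophosphorane is far more basic than the tertiary amines that cyclise such chalcones only sluggishly and with low ee, so it breaks the O–H···O=C chelate and ionises the phenol to a tight chiral aminophosphonium phenoxide ion pair. The thiourea N–H pair binds the enone oxygen and holds the cyclisation-competent rotamer that the 6'-OMe twist already favours. The phenoxide oxygen then attacks one enantiotopic face of Cβ, which sets C2 as S, and the aminophosphonium N–H protonates the enolate at the non-stereogenic C3 to release the catalyst. The 5-methoxyflavanone should be the favoured isomer and its C3–H is far less acidic than the phenol, so E1cB re-opening, the racemisation path, should be slow at 0 °C. Closest known reaction types: BIMP-catalysed intramolecular oxa-Michael addition of alcohols to α,β-unsaturated esters and amides, and amine–thiourea-catalysed cyclisation of α-carboxy-activated 2'-hydroxychalcones.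

**Compound list**
1 | 1,2,3,5-tetramethoxybenzene | COc1cc(OC)c(OC)c(OC)c1 | starting material
2 | 1-(2,3,4,6-tetramethoxyphenyl)ethan-1-one (not isolated) | CC(=O)c1c(OC)cc(OC)c(OC)c1OC | intermediate
3 | 1-(2-hydroxy-3,4,6-trimethoxyphenyl)ethan-1-one | CC(=O)c1c(OC)cc(OC)c(OC)c1O | intermediate
4 | 3,4-dimethoxybenzaldehyde (veratraldehyde) | COc1ccc(C=O)cc1OC | starting material
5 | 3-(3,4-dimethoxyphenyl)-3-hydroxy-1-(2-hydroxy-3,4,6-trimethoxyphenyl)propan-1-one (racemic, not isolated) | COc1ccc(C(O)CC(=O)c2c(OC)cc(OC)c(OC)c2O)cc1OC | intermediate
6 | (E)-3-(3,4-dimethoxyphenyl)-1-(2-hydroxy-3,4,6-trimethoxyphenyl)prop-2-en-1-one | COc1ccc(/C=C/C(=O)c2c(OC)cc(OC)c(OC)c2O)cc1OC | intermediate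
7 | (2S)-2-(3,4-dimethoxyphenyl)-5,7,8-trimethoxy-2,3-dihydro-4H-chromen-4-one | COc1ccc([C@@H]2CC(=O)c3c(OC)cc(OC)c(OC)c3O2)cc1OC | target

**Total step count:** 3
**Longest linear sequence:** 3 (1 → 3 → 6 → 7)

**Steps most likely to fail, with fallbacks**

Step 3 (the proposed new cyclisation) is the main risk. The ee may be low, the sense of induction cannot be predicted for this new substrate class, and the product can racemise by retro-oxa-Michael opening if left with the base. The electron-rich β-aryl group may also slow turnover. Read the configuration on the first run by chiral HPLC and CD (2S-flavanones show a positive band near 330 nm and a negative one near 290 nm). If the catalyst enantiomer tried in that run gives 2R, switch to the other. Chalcone 6 must be free of racemic flavanone before use.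

The fallback uses known chemistry and moves the stereo-defining bond to C2–aryl; it sets out from 3 and comes back at 7. Compound 3 is condensed with N,N-dimethylformamide dimethyl acetal (PhMe, 100 °C) to the enaminone (E)-3-(dimethylamino)-1-(2-hydroxy-3,4,6-trimethoxyphenyl)prop-2-en-1-one F1. F1 closes with conc. HCl in CH2Cl2 at rt to the chromone 5,7,8-trimethoxy-4H-chromen-4-one F2. Pd(II)/pyridine-oxazoline-catalysed asymmetric conjugate addition of 3,4-dimethoxyphenylboronic acid to F2 (Pd(OCOCF3)2 5 mol%, t-BuPyOx 6 mol%, NH4PF6, H2O, ClCH2CH2Cl, 60 °C) then gives 7. Use the ligand hand that delivers the 2S series; (R)-t-BuPyOx is expected, by analogy with the facial model for cyclic enones, and should be confirmed by CD.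

Step 1 may over-demethylate, stop at 2, or cleave the wrong ortho ether. Check the regiochemistry of 3 by NOE: H-5 must show contacts to two OMe groups, whereas the unwanted 6-hydroxy-2,3,4-trimethoxy isomer shows only one. The fallback separates acylation from ether cleavage and avoids Lewis-acid acylation; it sets out from 1 and comes back at 3. Compound 1 is lithiated at one of its two equivalent positions, each flanked by two OMe groups (n-BuLi, TMEDA, THF, 0 °C). The aryllithium is acylated with N-methoxy-N-methylacetamide (−78 °C → rt) to give 2, now isolated. Compound 2 is then treated with BCl3 (1.1 equiv, CH2Cl2, −78 → 0 °C), which cleaves a single carbonyl-chelated ortho ether under milder, titratable conditions, to give 3.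

Step 2 may stall because both partners are electron-rich and the ketone is di-ortho-substituted, or the chalcone may partly close to racemic flavanone on work-up. The fallback forms the aryl–carbonyl bond instead of the enone bond; it sets out from 1 and comes back at 6. Commercial (E)-3,4-dimethoxycinnamic acid is converted with oxalyl chloride and cat. DMF (CH2Cl2, rt) into (E)-3-(3,4-dimethoxyphenyl)prop-2-enoyl chloride F3. Friedel–Crafts acylation of 1 with F3 (AlCl3 2.2 equiv, Et2O/CH2Cl2, 0 °C → rt) first gives (E)-3-(3,4-dimethoxyphenyl)-1-(2,3,4,6-tetramethoxyphenyl)prop-2-en-1-one F4. F4 loses its chelated, buttressed ortho methyl group in the same pot, as in step 1, and gives 6 after cold acidic work-up.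

**Further compounds**
F1 | step 3 | (E)-3-(dimethylamino)-1-(2-hydroxy-3,4,6-trimethoxyphenyl)prop-2-en-1-one | CN(C)/C=C/C(=O)c1c(OC)cc(OC)c(OC)c1O
F2 | step 3 | 5,7,8-trimethoxy-4H-chromen-4-one | O=c1ccoc2c(OC)c(OC)cc(OC)c12
F0 | step 1 | none | none
F3 | step 2 | (E)-3-(3,4-dimethoxyphenyl)prop-2-enoyl chloride | COc1ccc(/C=C/C(Cl)=O)cc1OC
F4 | step 2 | (E)-3-(3,4-dimethoxyphenyl)-1-(2,3,4,6-tetramethoxyphenyl)prop-2-en-1-one | COc1ccc(/C=C/C(=O)c2c(OC)cc(OC)c(OC)c2OC)cc1OC
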